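## Analysis of the target

The target is a C30 bis-bicyclic ether. A methylenecyclohexane (ring A) is trans-fused to a 2,2-dimethyloxepan-3-ol (ring B), and a 1-methylcyclohexanol (ring C) is trans-fused to a 2,2-dimethyloxepan-3-one (ring D). The two bicycles are joined by a CH2CH2 chain between the ring A and ring C methine carbons.

There are eight stereocentres, four in each half. Rings A and C carry the same three contiguous centres in the same absolute sense: the CH bearing the ring-fusion oxygen, the methyl-bearing quaternary carbon, and the CH bearing the linker. Oxygen and linker are equatorial and on the same face as the axial angular methyl; the oxepane CH2 on the quaternary carbon is trans to the oxygen. Ring B adds an S-configured secondary carbinol next to the gem-dimethyl ether carbon. Ring C adds a tertiary carbinol whose hydroxyl is axial, syn to the angular methyl.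

The sensitive groups are the exocyclic methylene of ring A (acid, electrophilic oxidants), the tertiary alcohol (dehydration) and the enolisable ring D ketone. The difficulties are two quaternary carbons flanked by stereocentres, two seven-membered ethers closed at a tertiary carbon, the union of two hindered halves through an unactivated sp3–sp3 bond, and telling apart two oxepane oxygens in almost identical surroundings (one a hydroxyl, one a ketone).

The plan rests on ring C, and equally on ring A. Its sequence of O-bearing CH, methyl-bearing quaternary carbon, linker-bearing CH and a carbon that carries (or derives from) an exocyclic methylene is the pattern left when the radical from an internal 6,7-epoxide of a farnesyl chain closes onto the 2,3-alkene. The untouched prenyl arm on the quaternary carbon is then in place to become the oxepane.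

## Retrosynthetic reasoning

**End-game adjustments.** Target 22 is taken back to its ring B silyl ether 21, then to diol 20 and its bis-trimethylsilyl ether 19. The ring D ketone is the last oxidation because a ketone would not survive the carbanion used to join the halves. Different silyl groups on the ring B and ring D oxygens are the only handle for telling them apart. No skeletal bond is cut here.

**Linker.** Compound 19 is cut at the central CH2–CH2 bond, through sulfone 18, into sulfone 16 and triflate 17 (from alcohol 11). This cut gives two halves of equal size with the same ring pattern and touches no stereocentre; a cut at either ring-to-chain bond would. The forward reaction is alkylation of the sulfonyl-stabilised carbanion of 16 by 17, then reductive removal of the sulfonyl group. The electrophile sits on the ring A/B half because its CH2 has only one quaternary neighbour.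

**Ring C carbinol.** Sulfone 16 goes back through 15 and 14 to triol 13. The tertiary carbinol of 13 is cut at its methyl group to ketone 12, which is the ozonolysis product of methylene compound 9. The axial angular methyl, 1,3 to the carbonyl, should force equatorial entry of the methyl nucleophile and so give the axial hydroxyl.

**Ring A/B half.** Alcohol 11 comes from 9 by silylation (10) and removal of the acetate. Both halves therefore derive from the single bicycle 9, which halves the work on the ring systems.

**Oxepane.** In 9 the ether bond from the ring oxygen to the gem-dimethyl carbon is cut, leading to hydroxy epoxide 8 and, one step further, to alkene 7. The forward ring closure must take the 7-endo course at the tertiary epoxide carbon. The epoxide CH becomes the ring B carbinol, so its configuration is set by a reagent-controlled epoxidation of 7.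

**Six-membered ring.** In 7 the bond between the quaternary carbon and the acetoxymethyl-bearing CH is cut, giving the acyclic internal epoxide 6. This one bond closes the ring, creates the quaternary centre and its neighbour, and leaves the exocyclic methylene. The methylene is the handle for the ring C carbinol and is the finished ring A alkene.

**Precursor.** Epoxide 6 is cut between the epoxide-bearing CH2 and the prenyl CH2, giving epoxy triflate 5 (from epoxy alcohol 3) and the prenyl nucleophile 4. Compound 3 is the asymmetric epoxidation product of allylic alcohol 2, itself the allylic oxidation product of geranyl acetate 1. The hydroxymethyl group that directs the epoxidation thus becomes a chain carbon.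

## Alternatives that were turned down

**Alternative 1:** Ring B would be cut between its two adjacent CH2 carbons, and the ring closed by metathesis of diene A2 (a vinyl group on the quaternary carbon, a second one on the silyloxy-bearing carbon of the ether side chain). The second-generation Grubbs catalyst, RuCl2(H2IMes)(PCy3)(=CHPh), would expel ethylene and give oxepene A1.
- For: seven-membered ether formation by metathesis is dependable and tolerant of silyl ethers and ketals. All stereocentres of A1 exist before ring closure, so the key step carries no selectivity question. On this point it is stronger than the radical cyclisation.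
- Against: the step sets no stereocentre, and its alkene must then be hydrogenated. The three ring A centres, including the vinyl-bearing quaternary carbon, have to be built on a cyclohexane beforehand. The tertiary ether of A2 must be made intermolecularly between a hindered secondary alcohol and a fully substituted carbon. The ring A ketone, carried as a dioxolane, still needs methylenation, and ring C/D needs a second campaign.
- Comparison: the chosen route forms the carbocycle, two stereocentres and the methylene in one step from an acyclic terpene, closes the ether intramolecularly, and uses one intermediate for both halves.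

**Alternative 2:** The quaternary carbon would be cut from its 4-methylpent-3-enyl arm, and the neighbouring CH from its hydroxymethyl carbon, on the ring A enone A4. The 4-methylpent-3-enyl Grignard reagent with CuBr·SMe2 and Me3SiCl would add to the β-carbon anti to the silyloxy group. MeLi would regenerate the enolate, and formaldehyde would trap it to give A3.
- For: both new centres are set by substrate control on a ring, with no planar radical at the quaternary carbon. On this point it is stronger than the chosen plan. The ring ketone of A3 is already the carbonyl needed for the ring C carbinol, so no ozonolysis is needed.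
- Against: no ring is formed, and enantiopure A4 needs its own synthesis. Conjugate addition to a β,β-disubstituted enone next to a silyloxy-bearing carbon is sterically demanding, and γ-oxygenated enones can lose the γ-oxygen by electron transfer from the cuprate. The β-hydroxy ketone A3 is prone to retro-aldol cleavage and dehydration. For ring A the ketone must be methylenated beside that sensitive array.
- Comparison: the chosen route reaches the same substitution pattern in four steps from geranyl acetate and delivers the methylene directly, at the price of a less certain quaternary centre.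

**Alternative 3:** Rings A and B would be cut together: the bond between the quaternary carbon and the linker-bearing CH, and the ether bond to the gem-dimethyl carbon. This leads to the acyclic bis-epoxide A6 with a (Z)-allylsilane terminus. Me3SiOTf with 2,6-di-tert-butyl-4-methylpyridine would activate the terminal epoxide. The inner epoxide oxygen would attack its gem-dimethyl carbon, and the allylsilane would open the resulting epoxonium ion at the methyl-bearing carbon with inversion. Loss of silicon would give A5.
- For: two rings, one C–C and one C–O bond, and the methylene are formed in one step. The anti opening transfers the epoxide configuration to the quaternary carbon stereospecifically, which the radical route cannot do. On step economy for one half, and on that stereochemical point, it is stronger.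
- Against: A6 needs two enantioselective epoxidations in the presence of an allylsilane alkene that is itself oxidisable, and a geometrically pure trisubstituted allylsilane. Cationic cascades of this kind branch into premature proton loss, smaller cyclic ethers and protodesilylation.
- Comparison: the chosen plan separates the carbocyclisation and the ether closure into two steps whose selectivities can be addressed one at a time. Its precursor needs only a tartrate-controlled epoxidation, and the radical step runs under neutral conditions that spare the acetate and the prenyl alkene.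

Key step: step 4

Remark on the chemistry: compound 4 is taken as its commercial THF solution (otherwise made from prenyl chloride and magnesium), and the ketone catalyst of step 5 is the L-fructose-derived enantiomer of the usual D-fructose-derived ketone, taken as available from L-sorbose.

## Route

Step 1
Reactants: 1 geranyl acetate
Product: 2 (2E,6E)-8-hydroxy-3,7-dimethylocta-2,6-dien-1-yl acetate
Conditions: SeO2 (0.1 equiv), t-BuOOH, salicylic acid (0.1 equiv), CH2Cl2, rt
Reagents that add atoms: tert-butyl hydroperoxide, CC(C)(C)OO (the hydroxyl oxygen, passed on through SeO2)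
Why: Catalytic SeO2 allylic oxidation (ene reaction, then [2,3]-sigmatropic shift) attacks the electron-rich terminal alkene at its (E)-methyl group; the 2,3-alkene is deactivated by the allylic acetate.

Step 2
Reactants: 2 (2E,6E)-8-hydroxy-3,7-dimethylocta-2,6-dien-1-yl acetate
Product: 3 (2E)-5-[(2S,3S)-3-(hydroxymethyl)-3-methyloxiran-2-yl]-3-methylpent-2-en-1-yl acetate
Conditions: Ti(OiPr)4 (0.1 equiv), L-(+)-diethyl tartrate (0.12 equiv), t-BuOOH, 4 Å molecular sieves, CH2Cl2, −20 °C
Reagents that add atoms: tert-butyl hydroperoxide, CC(C)(C)OO (the epoxide oxygen)
Why: Sharpless asymmetric epoxidation; only the alkene of the allylic alcohol is bound to titanium, and L-(+)-tartrate gives the (2S,3S)-epoxy alcohol from an (E)-2-methylalk-2-en-1-ol, which fixes the future O-bearing CH of rings A and C.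

Step 3
Reactants: 3 (2E)-5-[(2S,3S)-3-(hydroxymethyl)-3-methyloxiran-2-yl]-3-methylpent-2-en-1-yl acetate; 4 prenylmagnesium chloride
Product: 6 (6S,7S)-6,7-epoxyfarnesyl acetate, via epoxy triflate 5 (not isolated)
Conditions: Tf2O, 2,6-lutidine, CH2Cl2, −78 °C; crude 5, then 4, CuI (0.1 equiv), THF, −78 → −40 °C
Reagents that add atoms: prenylmagnesium chloride 4, CC(C)=CC[Mg]Cl (the prenyl group); trifluoromethanesulfonic anhydride, O=S(=O)(OS(=O)(=O)C(F)(F)F)C(F)(F)F (triflyl group of intermediate 5 only)
Why: Copper-catalysed cross-coupling of a Grignard reagent with a primary alkyl triflate; copper directs bond formation to the unsubstituted terminus of the prenyl unit, and at −78 °C the triflate reacts far faster than the allylic acetate or the trisubstituted epoxide, whose configuration is untouched.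

Step 4
Reactants: 6 (6S,7S)-6,7-epoxyfarnesyl acetate
Product: 7 [(1R,2S,3S)-3-hydroxy-2-methyl-6-methylidene-2-(4-methylpent-3-en-1-yl)cyclohexyl]methyl acetate
Conditions: Cp2TiCl2 (2.5 equiv), Mn dust (8 equiv), THF (degassed), rt; then dilute aq. HCl
Reagents that add atoms: none
Why: Cp2TiCl (trivalent titanium, formed from Cp2TiCl2 and Mn) transfers one electron to the epoxide, whose C–O bond breaks at the fully substituted carbon to give a tertiary β-titanoxy radical; this is the established reductive epoxide-opening radical cyclisation of epoxypolyprenes, applied to an internal epoxide. The radical adds to the unsubstituted end of the allylic-acetate alkene in a 6-endo-trig closure, forming the bond from the quaternary carbon to the acetoxymethyl-bearing carbon and placing the new radical on the methyl-bearing ring carbon. A second Cp2TiCl captures that radical, and the alkyltitanium loses a β-hydrogen from the methyl group as Cp2Ti(H)Cl, leaving the exocyclic methylene and no further stereocentre. The carbinol carbon keeps the S configuration of the epoxide because its C–O bond is never broken. The acetoxymethyl-bearing carbon is set by the E geometry of the alkene in a chair transition state, which places the acetoxymethyl group equatorial, 1,3-cis to the titanoxy group. The quaternary carbon is re-formed from a planar radical, so its configuration rests on the chair alone: the 4-methylpent-3-enyl arm should take the equatorial site and leave the methyl axial, because an axial CH2R group between two equatorially substituted neighbours meets syn-pentane contacts on both sides. Regioselective opening is secured by the tertiary radical, and 6-endo over 5-exo addition by attack at the less substituted alkene carbon; the prenyl alkene is spared because the radical could reach it only through a four-membered ring or a 5-endo closure.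

Step 5
Reactants: 7 [(1R,2S,3S)-3-hydroxy-2-methyl-6-methylidene-2-(4-methylpent-3-en-1-yl)cyclohexyl]methyl acetate
Product: 8 [(1R,2S,3S)-2-{2-[(2S)-3,3-dimethyloxiran-2-yl]ethyl}-3-hydroxy-2-methyl-6-methylidenecyclohexyl]methyl acetate
Conditions: 1,2:4,5-di-O-isopropylidene-β-L-erythro-2,3-hexodiulo-2,6-pyranose (0.3 equiv), KHSO5 (as the triple salt 2KHSO5·KHSO4·K2SO4), K2CO3, Bu4NHSO4, MeCN/CH2(OMe)2/aq. Na2B4O7 buffer, 0 °C
Reagents that add atoms: potassium peroxymonosulfate, [K+].[O-]OS(=O)(=O)O (the epoxide oxygen, through the dioxirane of the ketone)
Why: Shi epoxidation; the chiral dioxirane reacts with the electron-rich trisubstituted alkene much faster than with the hindered 1,1-disubstituted methylene, and the L-fructose-derived ketone gives the S epoxide (mirror image of the R selectivity of the D-fructose-derived ketone) under reagent control, remote from the ring.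

Step 6
Reactants: 8 [(1R,2S,3S)-2-{2-[(2S)-3,3-dimethyloxiran-2-yl]ethyl}-3-hydroxy-2-methyl-6-methylidenecyclohexyl]methyl acetate
Product: 9 [(3S,5aS,6R,9aS)-3-hydroxy-2,2,5a-trimethyl-7-methylidenedecahydro-1-benzoxepin-6-yl]methyl acetate
Conditions: BF3·OEt2 (0.3 equiv), CH2Cl2, −78 → −40 °C
Reagents that add atoms: none
Why: Lewis-acid-promoted intramolecular epoxide opening; the activated epoxide has cationic character at its gem-dimethyl carbon, so the ring hydroxyl attacks there (7-endo) and closes the trans-fused oxepane, while the epoxide CH keeps its C–O bond and its S configuration and becomes the secondary carbinol.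

Step 7
Reactants: 9 [(3S,5aS,6R,9aS)-3-hydroxy-2,2,5a-trimethyl-7-methylidenedecahydro-1-benzoxepin-6-yl]methyl acetate
Product: 10 tert-butyldimethylsilyl ether of 9 at the oxepane hydroxyl
Conditions: t-BuMe2SiOTf, 2,6-lutidine, CH2Cl2, 0 °C
Reagents that add atoms: tert-butyldimethylsilyl trifluoromethanesulfonate, CC(C)(C)[Si](C)(C)OS(=O)(=O)C(F)(F)F
Why: Silyl triflate silylation of the hindered secondary alcohol; acetate and methylene are inert and no stereocentre is touched.

Step 8
Reactants: 10 tert-butyldimethylsilyl ether of 9
Product: 11 [(3S,5aS,6R,9aS)-3-(tert-butyldimethylsilyloxy)-2,2,5a-trimethyl-7-methylidenedecahydro-1-benzoxepin-6-yl]methanol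
Conditions: K2CO3, MeOH, rt
Reagents that add atoms: none
Why: Base-catalysed methanolysis removes the acetate; the secondary silyl ether is stable to K2CO3 in MeOH.

Step 9
Reactants: 9 [(3S,5aS,6R,9aS)-3-hydroxy-2,2,5a-trimethyl-7-methylidenedecahydro-1-benzoxepin-6-yl]methyl acetate
Product: 12 7-oxo analogue of 9 (methylene replaced by C=O; acetoxymethyl, oxepane hydroxyl and all stereocentres as in 9)
Conditions: O3, CH2Cl2/MeOH, −78 °C; then Me2S, −78 °C → rt
Reagents that add atoms: ozone, [O-][O+]=O (the carbonyl oxygen)
Why: Ozonolysis of the only alkene gives the ring C ketone and formaldehyde; the neutral reductive work-up avoids enolisation, and the α-stereocentre already holds its more stable equatorial acetoxymethyl group.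

Step 10
Reactants: 12 7-oxo analogue of 9
Product: 13 6-(hydroxymethyl)-2,2,5a,7-tetramethyldecahydro-1-benzoxepine-3,7-diol (7-hydroxyl axial and cis to the 5a-methyl, 7-methyl equatorial; other centres as in 9)
Conditions: MeMgBr (6 equiv), CeCl3 (anhydrous, 6 equiv), THF, −78 → 0 °C
Reagents that add atoms: methylmagnesium bromide, C[Mg]Br (the carbinol methyl group)
Why: Organocerium-modified Grignard addition (Imamoto conditions) suppresses enolisation of the β-acetoxy ketone; the axial angular methyl 1,3 to the carbonyl blocks the axial trajectory, so methyl enters equatorially and the new hydroxyl is axial, as with 3,3,5-trimethylcyclohexanone. Excess reagent then cleaves the acetate by double addition.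

Step 11
Reactants: 13 6-(hydroxymethyl)-2,2,5a,7-tetramethyldecahydro-1-benzoxepine-3,7-diol
Product: 14 phenyl sulfide of 13 (primary CH2OH replaced by CH2SPh)
Conditions: PhSSPh, n-Bu3P, pyridine, rt → 50 °C
Reagents that add atoms: diphenyl disulfide, c1ccccc1SSc1ccccc1 (the phenylthio group)
Why: Hata–Mukaiyama thioetherification; the primary alcohol is activated as an alkoxyphosphonium ion and displaced by thiophenolate, while the neopentyl-type secondary and the tertiary hydroxyl do not react.

Step 12
Reactants: 14 phenyl sulfide of 13
Product: 15 phenyl sulfone (CH2SO2Ph; secondary and tertiary hydroxyl free)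
Conditions: mCPBA (2.2 equiv), NaHCO3, CH2Cl2, 0 °C → rt
Reagents that add atoms: 3-chloroperoxybenzoic acid, OOC(=O)c1cccc(Cl)c1 (the two sulfone oxygens)
Why: Peracid oxidation of the sulfide through the sulfoxide to the sulfone; no alkene is present at this stage, and alcohols and ethers are inert.

Step 13
Reactants: 15 phenyl sulfone
Product: 16 bis(trimethylsilyl) ether of 15 (secondary and tertiary hydroxyl silylated)
Conditions: Me3SiOTf, 2,6-lutidine, CH2Cl2, −78 → 0 °C
Reagents that add atoms: trimethylsilyl trifluoromethanesulfonate, C[Si](C)(C)OS(=O)(=O)C(F)(F)F
Why: Silyl triflate silylation is strong enough for the hindered axial tertiary alcohol as well as the secondary one, so the carbanion step meets no acidic proton.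

Step 14
Reactants: 16 bis(trimethylsilyl) ether of 15; 11 [(3S,5aS,6R,9aS)-3-(tert-butyldimethylsilyloxy)-2,2,5a-trimethyl-7-methylidenedecahydro-1-benzoxepin-6-yl]methanol
Product: 18 coupled sulfone (both bicycles joined through CH2–CH(SO2Ph); mixture of epimers at the sulfonyl-bearing carbon), via primary triflate 17 (not isolated)
Conditions: 11, Tf2O, 2,6-di-tert-butyl-4-methylpyridine, CH2Cl2, −78 °C; 16, n-BuLi, THF/HMPA, −78 °C; then crude 17, −78 → −30 °C
Reagents that add atoms: trifluoromethanesulfonic anhydride, O=S(=O)(OS(=O)(=O)C(F)(F)F)C(F)(F)F (triflyl group of intermediate 17 only)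
Why: Alkylation of an α-sulfonyl carbanion by a primary alkyl triflate (Julia-type fragment union); the triflate is chosen because both partners are β-branched, and the electrophile sits on the half whose CH2 has only one quaternary neighbour. The new sulfonyl-bearing stereocentre is removed in step 15.

Step 15
Reactants: 18 coupled sulfone
Product: 19 desulfonylated bis-bicycle (linker CH2CH2; ring B tert-butyldimethylsilyl ether, ring D and ring C trimethylsilyl ethers)
Conditions: Na(Hg) (5%), Na2HPO4, MeOH/THF, −20 °C → rt
Reagents that add atoms: none
Why: Reductive desulfonylation by electron transfer from sodium amalgam in buffered methanol; the isolated methylene, the silyl ethers and the oxepanes are untouched.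

Step 16
Reactants: 19 desulfonylated bis-bicycle
Product: 20 diol (ring D secondary and ring C tertiary hydroxyl free; ring B silyl ether kept)
Conditions: pyridinium p-toluenesulfonate (0.2 equiv), MeOH/CH2Cl2, 0 °C → rt
Reagents that add atoms: none
Why: Mild acid methanolysis cleaves trimethylsilyl ethers far faster than the hindered secondary tert-butyldimethylsilyl ether, which exposes the ring D hydroxyl and leaves the ring B one masked.

Step 17
Reactants: 20 diol
Product: 21 ring D ketone (ring B tert-butyldimethylsilyl ether of the target)
Conditions: Dess–Martin periodinane, NaHCO3, CH2Cl2, rt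
Reagents that add atoms: none
Why: Dess–Martin oxidation converts the only secondary alcohol into the ketone under buffered conditions; the tertiary alcohol cannot be oxidised and the methylene is inert.

Step 18
Reactants: 21 ring D ketone
Product: 22 CNP0160418.1 (target)
Conditions: Bu4NF, THF, rt → 45 °C
Reagents that add atoms: none
Why: Fluoride-induced desilylation; the ketone has no epimerisable α-stereocentre (its α-carbons are the gem-dimethyl carbon and a CH2), so the mild basicity is tolerated.

## Compound list

1 | geranyl acetate | CC(=O)OC/C=C(\C)CCC=C(C)C | starting material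
2 | (2E,6E)-8-hydroxy-3,7-dimethylocta-2,6-dien-1-yl acetate | CC(=O)OC/C=C(\C)CC/C=C(\C)CO | intermediate
3 | (2E)-5-[(2S,3S)-3-(hydroxymethyl)-3-methyloxiran-2-yl]-3-methylpent-2-en-1-yl acetate | CC(=O)OC/C=C(\C)CC[C@@H]1O[C@@]1(C)CO | intermediate
4 | prenylmagnesium chloride (3-methylbut-2-en-1-ylmagnesium chloride) | CC(C)=CC[Mg]Cl | starting material
5 | epoxy triflate, the trifluoromethanesulfonate of 3 | CC(=O)OC/C=C(\C)CC[C@@H]1O[C@@]1(C)COS(=O)(=O)C(F)(F)F | intermediate
6 | (6S,7S)-6,7-epoxyfarnesyl acetate, (2E)-3-methyl-5-[(2S,3S)-3-methyl-3-(4-methylpent-3-en-1-yl)oxiran-2-yl]pent-2-en-1-yl acetate | CC(=O)OC/C=C(\C)CC[C@@H]1O[C@@]1(C)CCC=C(C)C | intermediate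
7 | [(1R,2S,3S)-3-hydroxy-2-methyl-6-methylidene-2-(4-methylpent-3-en-1-yl)cyclohexyl]methyl acetate | CC(=O)OC[C@H]1[C@](C)(CCC=C(C)C)[C@@H](O)CCC1=C | intermediate
8 | [(1R,2S,3S)-2-{2-[(2S)-3,3-dimethyloxiran-2-yl]ethyl}-3-hydroxy-2-methyl-6-methylidenecyclohexyl]methyl acetate | CC(=O)OC[C@H]1[C@](C)(CC[C@@H]2OC2(C)C)[C@@H](O)CCC1=C | intermediate
9 | [(3S,5aS,6R,9aS)-3-hydroxy-2,2,5a-trimethyl-7-methylidenedecahydro-1-benzoxepin-6-yl]methyl acetate (trans-fused) | C=C1CC[C@@H]2OC(C)(C)[C@@H](O)CC[C@@]2(C)[C@@H]1COC(C)=O | intermediate
10 | tert-butyldimethylsilyl ether of 9 at the oxepane hydroxyl | C=C1CC[C@@H]2OC(C)(C)[C@@H](O[Si](C)(C)C(C)(C)C)CC[C@@]2(C)[C@@H]1COC(C)=O | intermediate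
11 | [(3S,5aS,6R,9aS)-3-(tert-butyldimethylsilyloxy)-2,2,5a-trimethyl-7-methylidenedecahydro-1-benzoxepin-6-yl]methanol | C=C1CC[C@@H]2OC(C)(C)[C@@H](O[Si](C)(C)C(C)(C)C)CC[C@@]2(C)[C@@H]1CO | intermediate
12 | 7-oxo analogue of 9 (ring ketone in place of the methylene; stereocentres as in 9) | O=C1CC[C@@H]2OC(C)(C)[C@@H](O)CC[C@@]2(C)[C@@H]1COC(C)=O | intermediate
13 | 6-(hydroxymethyl)-2,2,5a,7-tetramethyldecahydro-1-benzoxepine-3,7-diol (7-hydroxyl axial, cis to the 5a-methyl; other centres as in 9) | OC[C@H]1[C@]2(C)CC[C@H](O)C(C)(C)O[C@H]2CC[C@@]1(C)O | intermediate
14 | phenyl sulfide of 13 (CH2SPh in place of CH2OH) | c1ccccc1SC[C@H]1[C@]2(C)CC[C@H](O)C(C)(C)O[C@H]2CC[C@@]1(C)O | intermediate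
15 | phenyl sulfone of the ring C/D half (CH2SO2Ph; two free hydroxyls) | O=S(=O)(c1ccccc1)C[C@H]1[C@]2(C)CC[C@H](O)C(C)(C)O[C@H]2CC[C@@]1(C)O | intermediate
16 | bis(trimethylsilyl) ether of 15 | O=S(=O)(c1ccccc1)C[C@H]1[C@]2(C)CC[C@H](O[Si](C)(C)C)C(C)(C)O[C@H]2CC[C@@]1(C)O[Si](C)(C)C | intermediate
17 | primary triflate of 11 | C=C1CC[C@@H]2OC(C)(C)[C@@H](O[Si](C)(C)C(C)(C)C)CC[C@@]2(C)[C@@H]1COS(=O)(=O)C(F)(F)F | intermediate
18 | coupled sulfone, epimers at the sulfonyl-bearing linker carbon | C=C1CC[C@@H]2OC(C)(C)[C@@H](O[Si](C)(C)C(C)(C)C)CC[C@@]2(C)[C@@H]1CC([C@H]1[C@]2(C)CC[C@H](O[Si](C)(C)C)C(C)(C)O[C@H]2CC[C@@]1(C)O[Si](C)(C)C)S(=O)(=O)c1ccccc1 | intermediate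
19 | desulfonylated bis-bicycle with one tert-butyldimethylsilyl and two trimethylsilyl ethers | C=C1CC[C@@H]2OC(C)(C)[C@@H](O[Si](C)(C)C(C)(C)C)CC[C@@]2(C)[C@@H]1CC[C@H]1[C@]2(C)CC[C@H](O[Si](C)(C)C)C(C)(C)O[C@H]2CC[C@@]1(C)O[Si](C)(C)C | intermediate
20 | diol: ring D secondary and ring C tertiary hydroxyl free, ring B silyl ether | C=C1CC[C@@H]2OC(C)(C)[C@@H](O[Si](C)(C)C(C)(C)C)CC[C@@]2(C)[C@@H]1CC[C@H]1[C@]2(C)CC[C@H](O)C(C)(C)O[C@H]2CC[C@@]1(C)O | intermediate
21 | ring B tert-butyldimethylsilyl ether of the target (ring D ketone) | C=C1CC[C@@H]2OC(C)(C)[C@@H](O[Si](C)(C)C(C)(C)C)CC[C@@]2(C)[C@@H]1CC[C@H]1[C@]2(C)CCC(=O)C(C)(C)O[C@H]2CC[C@@]1(C)O | intermediate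
22 | CNP0160418.1 | C=C1CC[C@@H]2OC(C)(C)[C@@H](O)CC[C@@]2(C)[C@@H]1CC[C@H]1[C@]2(C)CCC(=O)C(C)(C)O[C@H]2CC[C@@]1(C)O | target

## Step count and least certain steps

Total step count: 18. Longest linear sequence: 16 steps (steps 1–6, 9–13 and 14–18); the ring A/B branch (steps 7 and 8) joins at step 14.

**Step 4 (key step).** The most likely failure is poor facial discrimination at the planar tertiary radical, so that the methyl and the 4-methylpent-3-enyl arm exchange axial and equatorial sites and the quaternary carbon forms as a mixture. Capture of the acyclic radical by Cp2TiCl before ring closure (giving an acyclic allylic alcohol), and hydrogen loss into the ring instead of from the methyl group, are further drains.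
Fallback: from 6, the same ring bond is closed in the cationic manifold (MeAlCl2, CH2Cl2, −78 °C). The alkene then attacks the fully substituted epoxide carbon anti to the breaking C–O bond, which transfers the configuration of the trans epoxide to the quaternary carbon stereospecifically (oxygen and homoprenyl arm equatorial, methyl axial). Proton loss gives 7, which must be separated from endocyclic alkene isomers. The route is rejoined at 7; this fallback makes no new compound (F0).

**Step 3.** Bond formation through the tertiary carbon of the prenyl nucleophile (allylic transposition) is the main risk; copper-mediated substitution of the allylic acetate or opening of the epoxide could compete if the temperature rises.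
Fallback: from 3, by way of triflate 5, allylmagnesium bromide and CuI (0.1 equiv) in THF at −78 °C give the terminal alkene F1; the allyl group has two identical termini, so no regiochemical question arises. Cross-metathesis of the terminal alkene F1 with excess 2-methylbut-2-ene and the second-generation Grubbs catalyst, RuCl2(H2IMes)(PCy3)(=CHPh), in CH2Cl2 installs the trisubstituted alkene and returns to 6.

**Step 6.** Attack of the hydroxyl at the secondary epoxide carbon (six-membered ether by the exo course) instead of the tertiary one, and a hydride shift in the activated epoxide leading to a ketone, are the likely failures.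
Fallback: from 7 (bypassing step 5), Hg(OCOCF3)2 in MeCN at 0 °C adds the ring hydroxyl to the prenyl alkene in the Markovnikov sense, at the gem-dimethyl carbon, and NaCl gives the chloromercurio-oxepane F2. Oxidative demercuration (O2, NaBH4, DMF) gives 9 together with its epimer at the oxepane carbinol carbon F3. Dess–Martin oxidation of the mixture gives the oxepanone F4. Reduction with catecholborane and (R)-tetrahydro-1-methyl-3,3-diphenyl-1H,3H-pyrrolo[1,2-c][1,3,2]oxazaborole (0.2 equiv) in toluene at −78 °C differentiates the gem-dimethyl ether carbon from the CH2 group and returns to 9.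

**Step 10.** Enolisation of the β-acetoxy ketone followed by loss of acetate (β-elimination) before the methyl group adds, or incomplete equatorial selectivity of the addition, are the likely failures.
Fallback: from 9, K2CO3 in MeOH gives the diol F5, and t-BuMe2SiCl with imidazole silylates only the primary hydroxyl to give F6. Ozonolysis (O3, then Me2S) gives the β-silyloxy ketone F7, in which the β-oxygen is a far poorer leaving group. MeMgBr with CeCl3 gives the tertiary carbinol F8, and Bu4NF removes the primary silyl group and returns to 13.

**Step 14.** Slow SN2 displacement between two β-branched partners is the risk, so that decomposition of the triflate (elimination, or ionisation assisted by the homoallylic alkene) or proton transfer outruns C–C bond formation.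
Fallback: from 11 and 16, Dess–Martin oxidation of 11 gives the aldehyde F9, to which the lithiated sulfone 16 adds at −78 °C (carbonyl addition is much less sensitive to β-branching) to give the β-hydroxy sulfone F10. MsCl and Et3N, then DBU, eliminate to the vinyl sulfone F11, and conjugate reduction with NaBH4 in EtOH/THF returns to 18.

## Further compounds

F0 | step 4 | none | none
F1 | step 3 | (2E)-5-[(2S,3S)-3-(but-3-en-1-yl)-3-methyloxiran-2-yl]-3-methylpent-2-en-1-yl acetate | CC(=O)OC/C=C(\C)CC[C@@H]1O[C@@]1(C)CCC=C
F2 | step 6 | chloromercurio-oxepane, 3-(chloromercurio) analogue of 9 (both configurations at the mercury-bearing carbon) | C=C1CC[C@@H]2OC(C)(C)C([Hg]Cl)CC[C@@]2(C)[C@@H]1COC(C)=O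
F3 | step 6 | (3R)-epimer of 9 at the oxepane carbinol carbon | C=C1CC[C@@H]2OC(C)(C)[C@H](O)CC[C@@]2(C)[C@@H]1COC(C)=O
F4 | step 6 | oxepan-3-one analogue of 9 | C=C1CC[C@@H]2OC(C)(C)C(=O)CC[C@@]2(C)[C@@H]1COC(C)=O
F5 | step 10 | diol from 9 (acetate removed) | C=C1CC[C@@H]2OC(C)(C)[C@@H](O)CC[C@@]2(C)[C@@H]1CO
F6 | step 10 | primary tert-butyldimethylsilyl ether of the diol | C=C1CC[C@@H]2OC(C)(C)[C@@H](O)CC[C@@]2(C)[C@@H]1CO[Si](C)(C)C(C)(C)C
F7 | step 10 | ring ketone with silyloxymethyl group | O=C1CC[C@@H]2OC(C)(C)[C@@H](O)CC[C@@]2(C)[C@@H]1CO[Si](C)(C)C(C)(C)C
F8 | step 10 | primary tert-butyldimethylsilyl ether of 13 | CC(C)(C)[Si](C)(C)OC[C@H]1[C@]2(C)CC[C@H](O)C(C)(C)O[C@H]2CC[C@@]1(C)O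
F9 | step 14 | aldehyde from 11 | C=C1CC[C@@H]2OC(C)(C)[C@@H](O[Si](C)(C)C(C)(C)C)CC[C@@]2(C)[C@@H]1C=O
F10 | step 14 | β-hydroxy sulfone (diastereomers at the two linker carbons) | C=C1CC[C@@H]2OC(C)(C)[C@@H](O[Si](C)(C)C(C)(C)C)CC[C@@]2(C)[C@@H]1C(O)C([C@H]1[C@]2(C)CC[C@H](O[Si](C)(C)C)C(C)(C)O[C@H]2CC[C@@]1(C)O[Si](C)(C)C)S(=O)(=O)c1ccccc1
F11 | step 14 | vinyl sulfone (alkene between the two linker carbons) | C=C1CC[C@@H]2OC(C)(C)[C@@H](O[Si](C)(C)C(C)(C)C)CC[C@@]2(C)[C@@H]1C=C([C@H]1[C@]2(C)CC[C@H](O[Si](C)(C)C)C(C)(C)O[C@H]2CC[C@@]1(C)O[Si](C)(C)C)S(=O)(=O)c1ccccc1
A1 | alternative 1 | ring A/B oxepene with dioxolane-protected ring A ketone, ring B tert-butyldimethylsilyl ether and tert-butyldiphenylsilyloxymethyl group | O1CCOC12CC[C@@H]3OC(C)(C)[C@@H](O[Si](C)(C)C(C)(C)C)C=C[C@@]3(C)[C@@H]2CO[Si](c1ccccc1)(c1ccccc1)C(C)(C)C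
A2 | alternative 1 | diene precursor of A1 (vinyl on the quaternary carbon, allylic silyl ether in the tertiary ether side chain) | O1CCOC12CC[C@H](OC(C)(C)[C@@H](O[Si](C)(C)C(C)(C)C)C=C)[C@@](C)(C=C)[C@@H]2CO[Si](c1ccccc1)(c1ccccc1)C(C)(C)C
A3 | alternative 2 | ring A hydroxymethyl ketone carrying the 4-methylpent-3-enyl arm | O=C1CC[C@H](O[Si](C)(C)C(C)(C)C)[C@@](C)(CCC=C(C)C)[C@@H]1CO
A4 | alternative 2 | 4-(tert-butyldimethylsilyloxy)-3-methylcyclohex-2-en-1-one, single enantiomer | O=C1CC[C@H](O[Si](C)(C)C(C)(C)C)C(C)=C1
A5 | alternative 3 | ring A/B bicycle with free ring B hydroxyl and pivaloyloxymethyl group | C=C1CC[C@@H]2OC(C)(C)[C@@H](O)CC[C@@]2(C)[C@@H]1COC(=O)C(C)(C)C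
A6 | alternative 3 | (2Z)-3-[(trimethylsilyl)methyl]-(6S,7S,10S)-6,7:10,11-diepoxy farnesyl-type pivalate | CC(C)(C)C(=O)OC/C=C(\C[Si](C)(C)C)CC[C@@H]1O[C@@]1(C)CC[C@@H]1OC1(C)C
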